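**Retrosynthetic overview**
1. Target 13 ⇐ tert-butyl ester 12 by acidolysis; the ring A acid stays masked as its tert-butyl ester throughout.
2. Each depside C(=O)–OAr bond is made together with the acyl ring it carries: phenol + acylketene 8 (from diketo-dioxinone 7) → aryl triketo ester → aldol aromatisation. Esterification of preformed, O-protected orsellinic acids is deliberately avoided.
3. Ring order: ring A comes from the starting material; ring B is built on the phenol oxygen of 4 and ring C on the free 4'-OH of didepside 10, both in one telescoped operation in which 10 is not isolated.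
4. Phenol 4 ⇐ sterically controlled Ir C–H borylation/oxidation of tert-butyl 2-methoxy-6-methylbenzoate 2 (from acid 1).
5. Reagent 7 ⇐ 2,2,6-trimethyl-4H-1,3-dioxin-4-one 5 by two successive C-acylations; it is made once and serves for both rings.

Assumption: the target SMILES has no stereocentre and no stereogenic double bond, so the compound is achiral and no stereocontrol is needed; all reagents without a number are bought.

**Step 1**
Reactants: 1 2-methoxy-6-methylbenzoic acid
Product: 2 tert-butyl 2-methoxy-6-methylbenzoate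
Conditions: Cl3CC(=NH)OtBu (2 equiv), CH2Cl2/cyclohexane, rt, 16 h
Reagents that add atoms: tert-butyl 2,2,2-trichloroacetimidate, CC(C)(C)OC(=N)C(Cl)(Cl)Cl
Why: Trichloroacetimidate esterification transfers tert-butyl to the carboxylate oxygen, so it is indifferent to the two ortho substituents that block carbonyl-addition esterification, and the tert-butyl ester has no arene C–H that could compete in step 2.

**Step 2**
Reactants: 2 tert-butyl 2-methoxy-6-methylbenzoate
Product: 4 tert-butyl 4-hydroxy-2-methoxy-6-methylbenzoate, via aryl pinacolboronate 3 (not isolated)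
Conditions: [Ir(OMe)(cod)]2 (1.5 mol%), dtbpy (3 mol%), B2pin2 (1.0 equiv), THF, 80 °C; evaporate volatiles; Oxone, acetone/H2O, rt, 15 min
Reagents that add atoms: bis(pinacolato)diboron, CC1(C)OB(OC1(C)C)B1OC(C)(C)C(C)(C)O1 (boron of 3 only); potassium peroxymonosulfate (Oxone), [K+].[O-]S(=O)(=O)OO (phenol oxygen of 4)
Why: Sterically controlled Ir-catalysed aromatic C–H borylation goes to C4, the only C–H without an ortho substituent, and one-pot Oxone oxidation of the C–B bond gives the phenol.

**Step 3**
Reactants: 5 2,2,6-trimethyl-4H-1,3-dioxin-4-one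
Product: 6 2,2-dimethyl-6-(2-oxopropyl)-4H-1,3-dioxin-4-one
Conditions: LiHMDS (2.0 equiv), THF, −78 °C; AcCl, −78 → −20 °C; aq. NH4Cl
Reagents that add atoms: acetyl chloride, CC(=O)Cl
Why: γ-Deprotonation gives the lithium dienolate, which is C-acylated at the exocyclic carbon (crossed Claisen-type acylation), the second equivalent of base covering the more acidic product.

**Step 4**
Reactants: 6 2,2-dimethyl-6-(2-oxopropyl)-4H-1,3-dioxin-4-one
Product: 7 6-(2,4-dioxopentyl)-2,2-dimethyl-4H-1,3-dioxin-4-one
Conditions: LDA (3 equiv), THF, −78 → −40 °C; MeC(O)N(OMe)Me, −78 → 0 °C; 1 M HCl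
Reagents that add atoms: N-methoxy-N-methylacetamide, CC(=O)N(C)OC
Why: Dianion formation (Huckin–Weiler type) puts the most reactive carbanion on the terminal methyl, which is acylated by the Weinreb amide (Claisen condensation) through a chelated tetrahedral intermediate that prevents over-addition.

**Step 5**
Reactants: 4 tert-butyl 4-hydroxy-2-methoxy-6-methylbenzoate; 7 6-(2,4-dioxopentyl)-2,2-dimethyl-4H-1,3-dioxin-4-one (2.25 equiv in two charges)
Product: 12 tert-butyl 4-({4-[(2,4-dihydroxy-6-methylbenzoyl)oxy]-2-hydroxy-6-methylbenzoyl}oxy)-2-methoxy-6-methylbenzoate, via acylketene 8 (not isolated), via aryl triketo ester 9 (not isolated), via didepside ester 10 (not isolated), via didepside triketo ester 11 (not isolated)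
Conditions: 7 (1.1 equiv), PhMe, 110 °C, 1 h (N2 sweep); Et3N (3 equiv), CH2Cl2, rt; evaporate with PhMe chase (removes Et3N and H2O); 7 (1.15 equiv), PhMe, 110 °C, 1 h; Et3N (3 equiv), CH2Cl2, rt; 1 M HCl wash
Reagents that add atoms: none
Why: Thermal retro-hetero-Diels–Alder loss of acetone from 7 gives acylketene 8, which phenol 4 traps as the aryl 3,5,7-trioxooctanoate 9, and amine-mediated intramolecular aldol condensation (C2 onto the C7 ketone) with loss of water aromatises the chain to ring B of 10 with the depside ester already in place; because the only unhindered nucleophile in crude 10 is its free 4'-OH (the 2'-OH is hydrogen-bonded to and flanked by the neighbouring ester carbonyl), a second charge of 7 repeats the same ketene-trapping/aldol-aromatisation cycle through 11 to build ring C (phenol variant of the biomimetic resorcylate synthesis, run twice in one vessel and kept free of nucleophilic solvent to protect the aryl esters).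

**Step 6**
Reactants: 12 tert-butyl 4-({4-[(2,4-dihydroxy-6-methylbenzoyl)oxy]-2-hydroxy-6-methylbenzoyl}oxy)-2-methoxy-6-methylbenzoate
Product: 13 4-({4-[(2,4-dihydroxy-6-methylbenzoyl)oxy]-2-hydroxy-6-methylbenzoyl}oxy)-2-methoxy-6-methylbenzoic acid
Conditions: TFA/CH2Cl2 (1:2), Et3SiH (3 equiv), 0 °C → rt, 2 h
Reagents that add atoms: none
Why: Acidolysis of the tert-butyl ester (alkyl–oxygen fragmentation) is insensitive to the di-ortho substitution and leaves both aryl ester bonds and the phenols untouched, while triethylsilane reduces the tert-butyl cation to isobutane so it cannot alkylate the resorcinol ring.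

**Compound list**
1 | 2-methoxy-6-methylbenzoic acid | COc1cccc(C)c1C(=O)O | starting material
2 | tert-butyl 2-methoxy-6-methylbenzoate | COc1cccc(C)c1C(=O)OC(C)(C)C | intermediate
3 | tert-butyl 2-methoxy-6-methyl-4-(4,4,5,5-tetramethyl-1,3,2-dioxaborolan-2-yl)benzoate | COc1cc(B2OC(C)(C)C(C)(C)O2)cc(C)c1C(=O)OC(C)(C)C | intermediate
4 | tert-butyl 4-hydroxy-2-methoxy-6-methylbenzoate | COc1cc(O)cc(C)c1C(=O)OC(C)(C)C | intermediate
5 | 2,2,6-trimethyl-4H-1,3-dioxin-4-one | CC1=CC(=O)OC(C)(C)O1 | starting material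
6 | 2,2-dimethyl-6-(2-oxopropyl)-4H-1,3-dioxin-4-one | CC(=O)CC1=CC(=O)OC(C)(C)O1 | intermediate
7 | 6-(2,4-dioxopentyl)-2,2-dimethyl-4H-1,3-dioxin-4-one | CC(=O)CC(=O)CC1=CC(=O)OC(C)(C)O1 | intermediate
8 | 3,5,7-trioxooct-1-en-1-one (acylketene) | CC(=O)CC(=O)CC(=O)C=C=O | intermediate
9 | tert-butyl 2-methoxy-6-methyl-4-[(3,5,7-trioxooctanoyl)oxy]benzoate | COc1cc(OC(=O)CC(=O)CC(=O)CC(C)=O)cc(C)c1C(=O)OC(C)(C)C | intermediate
10 | tert-butyl 4-[(2,4-dihydroxy-6-methylbenzoyl)oxy]-2-methoxy-6-methylbenzoate | COc1cc(OC(=O)c2c(C)cc(O)cc2O)cc(C)c1C(=O)OC(C)(C)C | intermediate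
11 | tert-butyl 4-({2-hydroxy-6-methyl-4-[(3,5,7-trioxooctanoyl)oxy]benzoyl}oxy)-2-methoxy-6-methylbenzoate | COc1cc(OC(=O)c2c(C)cc(OC(=O)CC(=O)CC(=O)CC(C)=O)cc2O)cc(C)c1C(=O)OC(C)(C)C | intermediate
12 | tert-butyl 4-({4-[(2,4-dihydroxy-6-methylbenzoyl)oxy]-2-hydroxy-6-methylbenzoyl}oxy)-2-methoxy-6-methylbenzoate | COc1cc(OC(=O)c2c(C)cc(OC(=O)c3c(C)cc(O)cc3O)cc2O)cc(C)c1C(=O)OC(C)(C)C | intermediate
13 | 4-({4-[(2,4-dihydroxy-6-methylbenzoyl)oxy]-2-hydroxy-6-methylbenzoyl}oxy)-2-methoxy-6-methylbenzoic acid | COc1cc(OC(=O)c2c(C)cc(OC(=O)c3c(C)cc(O)cc3O)cc2O)cc(C)c1C(=O)O | target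

**Totals**
Total step count: 6. Longest linear sequence: 4 steps (1 → 2 → 4 → 12 → 13; the branch 5 → 6 → 7 → 12 → 13 is also 4).

**Steps most likely to fail**

Most at risk is step 5. The phenols 4 and 10 are weaker traps than an alcohol, so acylketene 8 may close on its own enol oxygen to a 4-hydroxy-2-pyranone. The aryl triketo esters 9 and 11 may also expel the phenoxide (Claisen closure or lactonisation) instead of undergoing the aldol. The second cycle runs on unpurified 10, must discriminate its 4'-OH from its 2'-OH, and must not scramble the first depside bond. The fallback sets out from 4 and comes back at 12, replacing ring construction by stepwise acylation with a preformed ring. Commercial orsellinic acid is perbenzylated (BnBr, K2CO3, DMF) to benzyl 2,4-bis(benzyloxy)-6-methylbenzoate F1. This is saponified (KOH, aqueous dioxane, reflux) to 2,4-bis(benzyloxy)-6-methylbenzoic acid F2. Steglich esterification of this acid with 4 (DCC, DMAP, CH2Cl2) gives tert-butyl 4-{[2,4-bis(benzyloxy)-6-methylbenzoyl]oxy}-2-methoxy-6-methylbenzoate F3. Hydrogenolysis (H2, Pd/C, EtOAc) removes both benzyl ethers and gives 10, which is isolated and purified here. Its free 4'-OH is acylated selectively with a second portion of 2,4-bis(benzyloxy)-6-methylbenzoic acid F2 (DCC, DMAP, CH2Cl2, 0 °C) to give tert-butyl 4-[(4-{[2,4-bis(benzyloxy)-6-methylbenzoyl]oxy}-2-hydroxy-6-methylbenzoyl)oxy]-2-methoxy-6-methylbenzoate F4. Hydrogenolysis (H2, Pd/C, EtOAc) then gives 12.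

Second is step 4. The enolisable Weinreb amide can simply protonate the dianion of 6, and the product consumes base, so conversion may be poor. The fallback sets out from 6 and comes back at 7, replacing the Claisen acylation by an aldol/oxidation pair. The dianion of 6 (LDA, THF, −78 °C) is added to acetaldehyde to give racemic 6-(4-hydroxy-2-oxopentyl)-2,2-dimethyl-4H-1,3-dioxin-4-one F5. Dess–Martin oxidation (CH2Cl2, rt) of the secondary alcohol then gives 7.

Third is step 3. The lithium dienolate of 5 can be O-acylated or acylated twice, and proton transfer from the more acidic product 6 quenches unreacted dienolate, so the yield may be low. The fallback sets out from 5 and comes back at 6, replacing the acylation by a vinylogous Mukaiyama aldol/oxidation pair. Dioxinone 5 is converted (LDA, TMSCl, THF, −78 °C) into its silyl dienol ether, trimethyl[(2,2-dimethyl-4-methylidene-4H-1,3-dioxin-6-yl)oxy]silane F6. Its BF3·OEt2-promoted addition to acetaldehyde (CH2Cl2, −78 °C) gives racemic 6-(2-hydroxypropyl)-2,2-dimethyl-4H-1,3-dioxin-4-one F7. Dess–Martin oxidation (CH2Cl2, rt) of the secondary alcohol then gives 6.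

**Further compounds**
F1 | step 5 | benzyl 2,4-bis(benzyloxy)-6-methylbenzoate | Cc1cc(OCc2ccccc2)cc(OCc2ccccc2)c1C(=O)OCc1ccccc1
F2 | step 5 | 2,4-bis(benzyloxy)-6-methylbenzoic acid | Cc1cc(OCc2ccccc2)cc(OCc2ccccc2)c1C(=O)O
F3 | step 5 | tert-butyl 4-{[2,4-bis(benzyloxy)-6-methylbenzoyl]oxy}-2-methoxy-6-methylbenzoate | COc1cc(OC(=O)c2c(C)cc(OCc3ccccc3)cc2OCc2ccccc2)cc(C)c1C(=O)OC(C)(C)C
F4 | step 5 | tert-butyl 4-[(4-{[2,4-bis(benzyloxy)-6-methylbenzoyl]oxy}-2-hydroxy-6-methylbenzoyl)oxy]-2-methoxy-6-methylbenzoate | COc1cc(OC(=O)c2c(C)cc(OC(=O)c3c(C)cc(OCc4ccccc4)cc3OCc3ccccc3)cc2O)cc(C)c1C(=O)OC(C)(C)C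
F5 | step 4 | 6-(4-hydroxy-2-oxopentyl)-2,2-dimethyl-4H-1,3-dioxin-4-one (racemic) | CC(O)CC(=O)CC1=CC(=O)OC(C)(C)O1
F6 | step 3 | trimethyl[(2,2-dimethyl-4-methylidene-4H-1,3-dioxin-6-yl)oxy]silane | C=C1C=C(O[Si](C)(C)C)OC(C)(C)O1
F7 | step 3 | 6-(2-hydroxypropyl)-2,2-dimethyl-4H-1,3-dioxin-4-one (racemic) | CC(O)CC1=CC(=O)OC(C)(C)O1
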